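# Proposed total synthesis of lepidine C

SEM = 2-(trimethylsilyl)ethoxymethyl throughout.

## Analysis of the target

Lepidine C (20) is an achiral diaryl ether that carries two (1H-imidazol-2-yl)methyl arms. Ring A is 1,2,4-trisubstituted: C1 holds the aryloxy oxygen, C2 the CH2–imidazole arm and C4 the methoxy group. Ring B is meta-disubstituted, with the ether oxygen at C1' and the second CH2–imidazole arm at C3'. There is no stereocentre, so the problem is one of regiochemistry and of handling two basic, metal-binding N–H imidazoles. The two methylene groups are doubly activated (benzylic and attached to an azole C2) and are best revealed late. The main difficulty is the ether bond to ring A: ring A is an electron-rich hydroquinone diether, so its C1–O bond cannot be made by SNAr on ring A itself. The strategy rests on the fact that C1 (O-aryl) and C4 (O-methyl) are para to each other with an acyl-level carbon at C2 next to C1. This is the pattern a 2-aryloxyfuran gives with a terminal alkynyl ketone: furan C2 becomes C1, the furan oxygen becomes the C4 oxygen, and the ynone supplies C2 with its carbonyl and C3.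

## Retrosynthetic reasoning

Target 20 to 19. The two N–H bonds are unveiled last. With SEM on N1 the imidazoles stay non-acidic and soluble through all base and organometallic steps, and the same group directs C2 lithiation in the fragment syntheses. The forward reaction only has to cleave two N,O-acetals without touching the aryl ethers.

19 to 17. Both methylene groups are traced back to diaryl ketones. The C2 carbon of ring A must be at acyl level for the ring-forming step, and the ring-B carbon is most easily attached to imidazole C2 as an acyl carbon. Both carbonyls then fall in one Wolff–Kishner operation.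

17 to 16. The O–CH3 bond is cut. The methoxy oxygen is the oxygen that emerges from the ring-forming step as a free phenol, so methylation directly follows it. It is done while the imidazole N3 atoms are still deactivated by the adjacent carbonyl groups, so that O- rather than N-methylation is secured.

16 to 10 and 14 (key disconnection). The C1–C2 and C3–C4 bonds of ring A are cut, which returns the 2-aryloxyfuran 10 and the ynone 14. This single disconnection sets all three ring-A substituents in their correct positions. It also moves the diaryl ether problem from an unactivated benzene ring to a furan, where it is easy to solve. The forward reaction must join furan C5 to the alkyne terminus and furan C2 to the acyl-bearing alkyne carbon, and the oxygen bridge must then open on the side of the aryloxy-bearing bridgehead.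

10 to 9, 8, and then 6 and 7. The furan C5–H bond is traced to a carboxyl group, and the furan C2–O bond is cut to the ketophenol 6 and the bromofuroate 7. The ester in 7 activates the bromide toward addition–elimination by a phenoxide. Once the ether is made, the ester is removed by saponification to 9 and protodecarboxylation to 10.

6 to 4 and 3. The bond between the carbonyl carbon and imidazole C2 is cut. The nucleophile is the lithiated imidazole 4, obtained from 2 and ultimately from imidazole 1. The electrophile is the nitrile 3. A nitrile is preferred to an ester because addition stops at the metalated ketimine 5, whereas an ester would allow a second addition to the ketone as it is released.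

14 to 13, 12 and 11. The bond between the carbonyl carbon and the alkyne is cut. The aldehyde 11 is N-protected to 12, an ethynyl nucleophile adds to give the carbinol 13, and a neutral oxidation gives the ynone 14, which is prepared immediately before use.

## Alternatives that were turned down

Alternative 1: Ring B is disconnected at C5'–C6' and C3'–C4'. In the forward direction the 4-aryloxy-2-pyrone A2, methyl 2-{4-[4-methoxy-2-(2-methoxy-2-oxoethyl)phenoxy]-2-oxo-2H-pyran-6-yl}acetate, adds ethynyl p-tolyl sulfone A3 across pyrone C3 and C6. The bridged lactone then aromatizes by a decarboxylative retro-[4+2] step to the sulfonyl diester A1.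
- For it: aromatization is irreversible and needs no directed bridge opening, and the sulfone both activates the alkyne and fixes the regiochemistry. On the first point it is stronger than the chosen route, whose oxygen bridge must open in one particular direction.
- Against it: the sulfonyl group at C4' is not part of the target and costs a reductive desulfonylation. 4-Oxygenated 2-pyrones are sluggish dienes. A2 needs its own multistep synthesis, including an ether bond from a hindered phenol to pyrone C4. Both imidazole rings would still have to be built from the two arylacetic esters, through enolizable and labile arylacetaldehyde-level intermediates.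
- Comparison: it spends the ring-forming step on ring B, the simpler meta-disubstituted ring. The chosen route spends it on ring A, where the substitution pattern is hard to assemble otherwise, leaves no extraneous atom in the ring, and brings both imidazoles in preformed.

Alternative 2: Both CH2–C2(imidazole) bonds are disconnected. In the forward direction the bis(benzyl chloride) A4, 2-(chloromethyl)-1-[3-(chloromethyl)phenoxy]-4-methoxybenzene, is coupled twice with 2-bromo-1-SEM-imidazole A5 under bipyridine-ligated nickel catalysis with a metallic reductant. This gives bis(N-SEM) lepidine C A6 (the same structure as compound 19).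
- For it: it is stronger than the chosen route in step count and redox economy. The methylene groups arrive at the correct oxidation level, and only SEM removal remains.
- Against it: no ring is formed, so the diaryl ether of A4 must still be made from two prefunctionalized benzenes and carried through reduction and chlorination. Two cross-electrophile couplings must both succeed in one molecule. Benzyl chlorides homocouple readily under such conditions, and with a bis-electrophile that leads to oligomers. The electron-rich 2-bromoazole A5 should undergo oxidative addition slowly, and the imidazole N3 atoms of A5 and A6 can bind nickel. The ring-A benzyl chloride, ortho to an oxygen donor, is also solvolysis-prone.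
- Comparison: the chosen route is longer, but each C–C bond to an imidazole is made by a stoichiometric carbonyl addition with a predictable outcome, and the risk is concentrated in one cycloaddition.

Alternative 3: Ring A is disconnected at C1–O and at the bond from C2 to its carboxyl carbon. In the forward direction fluoride releases 4-methoxybenzyne A8 from 4-methoxy-2-(trimethylsilyl)phenyl triflate A7. The phenoxide of methyl 3-hydroxybenzoate A9 adds to the aryne, and the resulting aryl anion is trapped by carbon dioxide A10 to give 5-methoxy-2-[3-(methoxycarbonyl)phenoxy]benzoic acid A11.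
- For it: it is stronger than the chosen route in convergence. One three-component step forms the diaryl ether and installs the C2 carbon from simple materials.
- Against it: the methoxy group of A8 is remote from both aryne carbons, so little regiochemical bias is expected, and the isomeric acid A12, 4-methoxy-2-[3-(methoxycarbonyl)phenoxy]benzoic acid, should form alongside A11 and be hard to separate. Protonation of the aryl anion competes with carboxylation, and the phenoxide of A9 is itself reversibly carboxylated by A10. The acid and the ester of A11 would then each have to be converted into an imidazolyl ketone and reduced, so the endgame is no shorter.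
- Comparison: in the chosen route the positions of the ring-A substituents are enforced by the mechanism (which furan atom is oxygen, which alkyne carbon bears the acyl group), not by a weak electronic preference.

Key step: step 9

Remark on numbering: metal salts formed by simple deprotonation of an O–H or N–H group (imidazolide, phenoxides, alkoxides, carboxylate) that react on in the same flask are treated as the ionized form of the numbered compound and get no number of their own.

## Route

Step 1
Reactants: 1 1H-imidazole
Product: 2 1-{[2-(trimethylsilyl)ethoxy]methyl}-1H-imidazole (1-SEM-imidazole)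
Conditions: NaH, THF, 0 °C; SEMCl, 0 °C → rt
Reagents that add atoms: 2-(trimethylsilyl)ethoxymethyl chloride (SEMCl), C[Si](C)(C)CCOCCl
Why: N-alkylation of sodium imidazolide; imidazole is symmetric, so only one product can form, and the SEM group later directs lithiation to C2 and is stable to base.

Step 2
Reactants: 2 1-SEM-imidazole; 3 3-hydroxybenzonitrile
Product: 6 (3-hydroxyphenyl)(1-SEM-imidazol-2-yl)methanone, via 2-lithio-1-SEM-imidazole 4 (not isolated), via N–H ketimine 5 (not isolated)
Conditions: 2, n-BuLi, THF, −78 °C; then 3 pretreated with NaH (THF, 0 °C), −78 → 0 °C; 1 M aq. HCl, rt; NaHCO3 to pH 7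
Reagents that add atoms: water, O
Why: Directed C2 lithiation of the N-SEM imidazole, then addition of the aryllithium to a nitrile, which stops at the N-metalated ketimine so that no second addition can occur; dilute acid at room temperature hydrolyses the ketimine to the diaryl ketone. The phenol is carried as its phenoxide, and SEM cleavage needs hot acid or fluoride, so it should survive the work-up.

Step 3
Reactants: 6 (3-hydroxyphenyl)(1-SEM-imidazol-2-yl)methanone; 7 methyl 5-bromofuran-2-carboxylate
Product: 8 methyl 5-[3-(1-SEM-imidazole-2-carbonyl)phenoxy]furan-2-carboxylate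
Conditions: Cs2CO3, DMF, 90 °C
Reagents that add atoms: none
Why: Nucleophilic aromatic substitution (addition–elimination) at furan C5, where the anionic adduct is stabilized by the ester at C2; the ketone and the SEM group are inert to carbonate.

Step 4
Reactants: 8 methyl 5-[3-(1-SEM-imidazole-2-carbonyl)phenoxy]furan-2-carboxylate
Product: 9 5-[3-(1-SEM-imidazole-2-carbonyl)phenoxy]furan-2-carboxylic acid
Conditions: LiOH·H2O, THF/MeOH/H2O, rt; then 1 M aq. HCl to pH 4, 0 °C
Reagents that add atoms: lithium hydroxide (hydroxide oxygen), [Li+].[OH-]
Why: Ester saponification; the 2-acylimidazole is not an acyl donor unless N3 is quaternized, and the acceptor-substituted aryloxyfuran tolerates the brief mildly acidic work-up.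

Step 5
Reactants: 9 5-[3-(1-SEM-imidazole-2-carbonyl)phenoxy]furan-2-carboxylic acid
Product: 10 [3-(furan-2-yloxy)phenyl](1-SEM-imidazol-2-yl)methanone
Conditions: Ag2CO3 (10 mol %), AcOH (5 mol %), DMSO, 120 °C
Reagents that add atoms: none
Why: Silver-catalysed protodecarboxylation of a heteroaryl-2-carboxylic acid: the silver carboxylate loses CO2 to a 2-furylsilver species that is protonated by the acid. The classical counterpart is copper/quinoline decarboxylation of 5-aryloxy-2-furoic acids, and the nearly neutral medium spares the acid-labile 2-aryloxyfuran and the SEM group.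

Step 6
Reactants: 11 1H-imidazole-2-carbaldehyde
Product: 12 1-SEM-1H-imidazole-2-carbaldehyde
Conditions: NaH, DMF, 0 °C; SEMCl, 0 °C → rt
Reagents that add atoms: 2-(trimethylsilyl)ethoxymethyl chloride (SEMCl), C[Si](C)(C)CCOCCl
Why: N-alkylation of the imidazolide; the two ring nitrogens are equivalent, so a single N-SEM aldehyde results.

Step 7
Reactants: 12 1-SEM-1H-imidazole-2-carbaldehyde
Product: 13 1-(1-SEM-imidazol-2-yl)prop-2-yn-1-ol (racemic)
Conditions: HC≡CMgBr, THF, 0 °C; then H2O (aq. NH4Cl buffer)
Reagents that add atoms: ethynylmagnesium bromide, C#C[Mg]Br
Why: 1,2-Addition of an alkynyl Grignard reagent to a heteroaryl aldehyde; the carbinol stereocentre is formed racemic and is removed in the next step.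

Step 8
Reactants: 13 1-(1-SEM-imidazol-2-yl)prop-2-yn-1-ol
Product: 14 1-(1-SEM-imidazol-2-yl)prop-2-yn-1-one
Conditions: MnO2 (activated, excess), CH2Cl2, rt; filtered and used at once
Reagents that add atoms: none
Why: MnO2 oxidation of an activated (propargylic and heterobenzylic) alcohol; the neutral heterogeneous oxidant avoids the bases and nucleophiles that would add to the terminal ynone.

Step 9
Reactants: 10 [3-(furan-2-yloxy)phenyl](1-SEM-imidazol-2-yl)methanone; 14 1-(1-SEM-imidazol-2-yl)prop-2-yn-1-one
Product: 16 {5-hydroxy-2-[3-(1-SEM-imidazole-2-carbonyl)phenoxy]phenyl}(1-SEM-imidazol-2-yl)methanone, via oxa-bridged adduct 15 (not isolated)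
Conditions: PhMe, 80 °C (N2, sealed); then PPTS (10 mol %), rt
Reagents that add atoms: none
Why: The electron-rich 2-aryloxyfuran 10 and the electron-poor terminal ynone 14 should combine in an intermolecular normal-demand Diels–Alder reaction, the known reaction type being the addition of 2-alkoxyfurans to acetylenic carbonyl compounds followed by opening to 4-alkoxyphenols. Bond formation should be asynchronous: the unsubstituted furan C5, which has the largest donor coefficient of a 2-oxygenated furan, leads onto the unhindered alkyne terminus, and the acyl-bearing alkyne carbon then closes onto the aryloxy-bearing furan C2, whose developing positive charge is stabilized by two oxygen atoms; this places the acyl group next to the aryloxy carbon. Ring A is thus closed by a two-bond [4+2] cycloaddition (C1–C2 and C3–C4) that gives the 7-oxanorbornadiene 15, not by cyclization of a chain. In 15 the bridge C–O bond at the aryloxy-bearing bridgehead ionizes, thermally or with PPTS, to a doubly allylic oxocarbenium ion, whereas cleavage at the other bridgehead lacks this stabilization; loss of the C4 proton then gives the phenol 16 with the furan oxygen as the C4 hydroxyl. The two bridgehead stereocentres of 15 form as a racemate and are erased on aromatization, so no stereocontrol is needed. The step needs regioselectivity (secured by the donor at furan C2 and the terminal alkyne), the correct direction of bridge opening (secured by the aryloxy donor), and cycloaddition in preference to Michael-type substitution at furan C5 (favoured by a non-polar solvent and the absence of acid during heating).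

Step 10
Reactants: 16 {5-hydroxy-2-[3-(1-SEM-imidazole-2-carbonyl)phenoxy]phenyl}(1-SEM-imidazol-2-yl)methanone
Product: 17 {5-methoxy-2-[3-(1-SEM-imidazole-2-carbonyl)phenoxy]phenyl}(1-SEM-imidazol-2-yl)methanone
Conditions: Me3SiCHN2 (2 M in hexanes), i-Pr2NEt, MeCN/MeOH 9:1, rt
Reagents that add atoms: trimethylsilyldiazomethane, C[Si](C)(C)C=[N+]=[N-]
Why: O-Methylation of a phenol by a diazoalkane: methanol removes the silyl group and the phenol protonates the diazo carbon, so only the acidic O–H is alkylated. The N3 atoms, which an alkyl halide might quaternize, are not touched, and diaryl ketones are inert to the reagent without a Lewis acid.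

Step 11
Reactants: 17 {5-methoxy-2-[3-(1-SEM-imidazole-2-carbonyl)phenoxy]phenyl}(1-SEM-imidazol-2-yl)methanone
Product: 19 bis(N-SEM) lepidine C, via bis-hydrazone 18 (not isolated)
Conditions: N2H4·H2O (excess), n-BuOH, 120 °C; concentrate (PhMe azeotrope); KOt-Bu, DMSO, 25 °C
Reagents that add atoms: none
Why: Wolff–Kishner reduction in its preformed-hydrazone, KOt-Bu/DMSO variant: the hydrazone anion tautomerizes to the diazene, loses N2, and the doubly benzylic carbanion is protonated. Diaryl ketone hydrazones are the most favourable substrates, and the room-temperature base stage leaves the SEM aminals and the aryl ethers alone.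

Step 12
Reactants: 19 bis(N-SEM) lepidine C
Product: 20 lepidine C
Conditions: 3 M aq. HCl, EtOH, 80 °C; then aq. NaHCO3
Reagents that add atoms: none
Why: Acid hydrolysis of the two N,O-acetals (SEM removal) through N-acyliminium-type ions and N-hydroxymethyl intermediates that release formaldehyde; the diaryl ether and the aryl methyl ether are stable to hot dilute HCl, and basification gives the free base.

## Compound list

1 | 1H-imidazole | c1c[nH]cn1 | starting material
2 | 1-{[2-(trimethylsilyl)ethoxy]methyl}-1H-imidazole (1-SEM-imidazole) | C[Si](C)(C)CCOCn1ccnc1 | intermediate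
3 | 3-hydroxybenzonitrile | N#Cc1cccc(O)c1 | starting material
4 | 2-lithio-1-SEM-imidazole | [Li]c1nccn1COCC[Si](C)(C)C | intermediate
5 | (3-hydroxyphenyl)(1-SEM-imidazol-2-yl)methanimine (N–H ketimine, formed as its metal salt, drawn neutral) | N=C(c1cccc(O)c1)c1nccn1COCC[Si](C)(C)C | intermediate
6 | (3-hydroxyphenyl)(1-SEM-imidazol-2-yl)methanone | O=C(c1cccc(O)c1)c1nccn1COCC[Si](C)(C)C | intermediate
7 | methyl 5-bromofuran-2-carboxylate | COC(=O)c1ccc(Br)o1 | starting material
8 | methyl 5-[3-(1-SEM-imidazole-2-carbonyl)phenoxy]furan-2-carboxylate | COC(=O)c1ccc(Oc2cccc(C(=O)c3nccn3COCC[Si](C)(C)C)c2)o1 | intermediate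
9 | 5-[3-(1-SEM-imidazole-2-carbonyl)phenoxy]furan-2-carboxylic acid | OC(=O)c1ccc(Oc2cccc(C(=O)c3nccn3COCC[Si](C)(C)C)c2)o1 | intermediate
10 | [3-(furan-2-yloxy)phenyl](1-SEM-imidazol-2-yl)methanone | c1coc(Oc2cccc(C(=O)c3nccn3COCC[Si](C)(C)C)c2)c1 | intermediate
11 | 1H-imidazole-2-carbaldehyde | O=Cc1ncc[nH]1 | starting material
12 | 1-SEM-1H-imidazole-2-carbaldehyde | O=Cc1nccn1COCC[Si](C)(C)C | intermediate
13 | 1-(1-SEM-imidazol-2-yl)prop-2-yn-1-ol (racemic) | C#CC(O)c1nccn1COCC[Si](C)(C)C | intermediate
14 | 1-(1-SEM-imidazol-2-yl)prop-2-yn-1-one | C#CC(=O)c1nccn1COCC[Si](C)(C)C | intermediate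
15 | 1-[3-(1-SEM-imidazole-2-carbonyl)phenoxy]-2-(1-SEM-imidazole-2-carbonyl)-7-oxabicyclo[2.2.1]hepta-2,5-diene (racemic oxa-bridged adduct) | O=C(c1nccn1COCC[Si](C)(C)C)C1=CC2C=CC1(Oc1cccc(C(=O)c3nccn3COCC[Si](C)(C)C)c1)O2 | intermediate
16 | {5-hydroxy-2-[3-(1-SEM-imidazole-2-carbonyl)phenoxy]phenyl}(1-SEM-imidazol-2-yl)methanone | O=C(c1nccn1COCC[Si](C)(C)C)c1cc(O)ccc1Oc1cccc(C(=O)c2nccn2COCC[Si](C)(C)C)c1 | intermediate
17 | {5-methoxy-2-[3-(1-SEM-imidazole-2-carbonyl)phenoxy]phenyl}(1-SEM-imidazol-2-yl)methanone | COc1ccc(Oc2cccc(C(=O)c3nccn3COCC[Si](C)(C)C)c2)c(C(=O)c2nccn2COCC[Si](C)(C)C)c1 | intermediate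
18 | bis-hydrazone of 17 (C=N geometry unspecified) | COc1ccc(Oc2cccc(C(=NN)c3nccn3COCC[Si](C)(C)C)c2)c(C(=NN)c2nccn2COCC[Si](C)(C)C)c1 | intermediate
19 | bis(N-SEM) lepidine C: 2-{5-methoxy-2-[3-((1-SEM-imidazol-2-yl)methyl)phenoxy]benzyl}-1-SEM-imidazole | COc1ccc(Oc2cccc(Cc3nccn3COCC[Si](C)(C)C)c2)c(Cc2nccn2COCC[Si](C)(C)C)c1 | intermediate
20 | lepidine C: 2-({5-methoxy-2-[3-(1H-imidazol-2-ylmethyl)phenoxy]phenyl}methyl)-1H-imidazole | COc1ccc(Oc2cccc(Cc3ncc[nH]3)c2)c(Cc2ncc[nH]2)c1 | target

## Step count and risk

Total: 12 steps. Longest linear sequence: 9 steps (steps 1, 2, 3, 4, 5, 9, 10, 11, 12 from imidazole 1). The ynone branch (steps 6–8) joins at step 9.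

Least certain steps:

Step 9 (key step). The aryloxy group, attached to an acyl-bearing ring, is a weaker donor than an alkoxy group, so the cycloaddition may be slow. Meanwhile the terminal ynone may be consumed by self-condensation through conjugate addition of an imidazole N3, or by conjugate addition of the product phenol. Michael-type substitution at furan C5 without ring closure, and hydrolytic opening of the aryloxyfuran by adventitious acid, are the other loss channels. Fallback: the route leaves the cycloaddition and sets out from nitrile 3 and the lithio reagent 4. Nitrile 3 is joined to 2-fluoro-5-methoxybenzonitrile by nucleophilic aromatic substitution (K2CO3, DMSO, 120 °C; fluoride activated by the ortho nitrile) to give 2-(3-cyanophenoxy)-5-methoxybenzonitrile F1. Two equivalents of 4 (from 2 as in step 2) add to both nitriles to give the bis(N–H ketimine) F2, which dilute aqueous HCl hydrolyses to the bis-ketone. The fallback comes back to the route at compound 17.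

Step 5. Loss of the carboxyl group may be accompanied by decomposition of the product under hot conditions, that is, hydrolytic or oxidative opening of the electron-rich 2-aryloxyfuran once the stabilizing carboxyl group is gone. Fallback: the carbon to be removed is changed from carboxyl to formyl. Setting out from ketophenol 6, displacement of the nitro group of 5-nitrofuran-2-carbaldehyde (K2CO3, DMSO, rt to 50 °C) gives 5-[3-(1-SEM-imidazole-2-carbonyl)phenoxy]furan-2-carbaldehyde F3. Decarbonylation with catalytic Pd(OAc)2 (cyclohexane, 140 °C, molecular sieves; Tsuji–Wilkinson-type decarbonylation) then comes back to the route at compound 10.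

Step 11. Hydrazone formation may stay incomplete at the hindered ring-A ketone, which is flanked by the aryloxy group and the N-SEM imidazole. Azine formation may occur on concentration, and the hydrazone nitrogen may displace the ortho aryloxy group intramolecularly. Partial SEM loss would be harmless, since step 12 removes the group anyway. Fallback: setting out from 17, NaBH4 (MeOH, 0 °C) gives the bis-carbinol F4 as a mixture of diastereomers. Acetylation (Ac2O, pyridine, DMAP) gives the bis-acetate F5, and hydrogenolysis of the two diarylmethyl acetates (H2, Pd/C, EtOH/AcOH) comes back to the route at compound 19.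

Step 2. Addition of 4 to the nitrile may be incomplete because the phenoxide salt aggregates or is poorly soluble at low temperature. Hydrolysis of the ketimine may also need acid strong enough to begin SEM loss. Fallback: the acyl donor is changed. Commercial 3-hydroxybenzoic acid is converted into 3-hydroxy-N-methoxy-N-methylbenzamide F6 (EDC·HCl, HOBt, MeNHOMe·HCl, i-Pr2NEt, CH2Cl2). Its sodium phenoxide is treated with 4 at −78 °C, and the chelated tetrahedral adduct collapses on aqueous NH4Cl work-up, which comes back to the route at compound 6.

## Further compounds

F1 | step 9 | 2-(3-cyanophenoxy)-5-methoxybenzonitrile | COc1ccc(Oc2cccc(C#N)c2)c(C#N)c1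
F2 | step 9 | bis(N–H ketimine) corresponding to 17 (drawn neutral) | COc1ccc(Oc2cccc(C(=N)c3nccn3COCC[Si](C)(C)C)c2)c(C(=N)c2nccn2COCC[Si](C)(C)C)c1
F3 | step 5 | 5-[3-(1-SEM-imidazole-2-carbonyl)phenoxy]furan-2-carbaldehyde | O=Cc1ccc(Oc2cccc(C(=O)c3nccn3COCC[Si](C)(C)C)c2)o1
F4 | step 11 | bis-carbinol from 17 (mixture of diastereomers) | COc1ccc(Oc2cccc(C(O)c3nccn3COCC[Si](C)(C)C)c2)c(C(O)c2nccn2COCC[Si](C)(C)C)c1
F5 | step 11 | bis-acetate of the bis-carbinol (mixture of diastereomers) | COc1ccc(Oc2cccc(C(OC(C)=O)c3nccn3COCC[Si](C)(C)C)c2)c(C(OC(C)=O)c2nccn2COCC[Si](C)(C)C)c1
F6 | step 2 | 3-hydroxy-N-methoxy-N-methylbenzamide | CON(C)C(=O)c1cccc(O)c1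
A1 | alternative 1 | methyl 2-{5-[4-methoxy-2-(2-methoxy-2-oxoethyl)phenoxy]-2-(p-tolylsulfonyl)phenyl}acetate | COC(=O)Cc1cc(Oc2ccc(OC)cc2CC(=O)OC)ccc1S(=O)(=O)c1ccc(C)cc1
A2 | alternative 1 | methyl 2-{4-[4-methoxy-2-(2-methoxy-2-oxoethyl)phenoxy]-2-oxo-2H-pyran-6-yl}acetate | COC(=O)CC1=CC(Oc2ccc(OC)cc2CC(=O)OC)=CC(=O)O1
A3 | alternative 1 | ethynyl p-tolyl sulfone | C#CS(=O)(=O)c1ccc(C)cc1
A4 | alternative 2 | 2-(chloromethyl)-1-[3-(chloromethyl)phenoxy]-4-methoxybenzene | COc1ccc(Oc2cccc(CCl)c2)c(CCl)c1
A5 | alternative 2 | 2-bromo-1-SEM-imidazole | Brc1nccn1COCC[Si](C)(C)C
A6 | alternative 2 | bis(N-SEM) lepidine C | COc1ccc(Oc2cccc(Cc3nccn3COCC[Si](C)(C)C)c2)c(Cc2nccn2COCC[Si](C)(C)C)c1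
A7 | alternative 3 | 4-methoxy-2-(trimethylsilyl)phenyl trifluoromethanesulfonate | COc1ccc(OS(=O)(=O)C(F)(F)F)c([Si](C)(C)C)c1
A8 | alternative 3 | 4-methoxybenzyne | COC1=CC#CC=C1
A9 | alternative 3 | methyl 3-hydroxybenzoate | COC(=O)c1cccc(O)c1
A10 | alternative 3 | carbon dioxide | O=C=O
A11 | alternative 3 | 5-methoxy-2-[3-(methoxycarbonyl)phenoxy]benzoic acid | COC(=O)c1cccc(Oc2ccc(OC)cc2C(=O)O)c1
A12 | alternative 3 | 4-methoxy-2-[3-(methoxycarbonyl)phenoxy]benzoic acid | COC(=O)c1cccc(Oc2cc(OC)ccc2C(=O)O)c1
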